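The constants were set for the occasion; no experiment stands behind them.

The easy step comes first: partner decays by first order into second intermediate, with a half-life of 19 s.

    partner → second intermediate (k1 = 0.036 s⁻¹)
    open intermediate + second intermediate → target (k2 = 3.9 L mol⁻¹ s⁻¹)
    substrate ⇌ open intermediate (K3 = 2.0, k3 = 0.0079 s⁻¹)
    substrate + target ⇌ idle adduct, settled at all times (K4 = 24 L mol⁻¹)

- beta: substrate 10 mM; partner 15.0 mM; time 25 s
- theta: substrate 10 mM; partner 15.0 mM; time 50 s

- which of these there is most of at the end, counted by the substrate in it, beta (open intermediate / target / substrate)
- which of these there is most of at the end, counted by the substrate in it, theta (open intermediate / target / substrate)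
- amount of the one of these that there is most of at the end, in percent of the substrate charged, beta
- amount of the one of these that there is most of at the end, in percent of the substrate charged, theta

- a species is counted by the substrate in it: one idle adduct counts as two
- amounts and yields of target count idle adduct too
- in an amount of target, one idle adduct counts as one target
- run time (beta): 25 s

Open intermediate has two exits: it falls back with constant 0.00395 s⁻¹, or it couples with second intermediate. The quantity to carry is the crossing fraction, the share of the partner charge which, standing as second intermediate, makes these two exits equally fast: 0.0675.

This reckoning draws second intermediate first, ignoring its use in coupling. Its fraction starts at zero, rises as one minus the partner decay, and passes the crossing at 1.94 s, far earlier than 25 s. By 25 s the fraction is 0.593, and by 50 s it is 0.835, so falling back is 0.114 and then 0.0808 of coupling. Past that crossing this reckoning treats the opening of substrate as one-way.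

The substrate fraction starts with a slope of 0.0079 s⁻¹ and is reckoned as a plain forward decay. Its half-life by the forward opening, the way back not counted, is 88 s, longer than 50 s, so neither asked time lies past that half-way mark. The reckoning gives 82.1 % in beta and 67.4 % in theta. Each is more than half, so substrate leads in both flasks.

The forecast names substrate at 82.5 % for beta and substrate at 67.5 % for theta, slightly above this reckoning, on the ground that “Most material is therefore still free substrate at both times”.

The simulation gives substrate at 82.1 % in beta and substrate at 67.0 % in theta. In theta at 15.0 s, open intermediate fell back at 0.17 of the rate at which it went on.

In the neighbour, theta read at 80 s, second intermediate is reckoned, its use in coupling again ignored, at 0.944 of the partner charge, still above the crossing fraction, so forward decay of substrate gives 53.2 %. That flask holds 53.0 % of substrate.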